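**Retrosynthetic overview**

1. The route rests on the 1,4-diketone C4(=O)–C3–C3''–C4''(=O) that joins rings C and C''. Each carbonyl sits on a trioxygenated ring A, and each of C3 and C3'' lies next to an aryl ether carbon (C2, C2''). This is a C3≡C3'' alkyne that has been hydroacylated twice by two salicylaldehyde-type formyl groups.
2. C4–C3 and C4''–C3'' are cut together, leading back to the bis(2-formylaryl) ether 12 of a 1,4-diarylbut-2-yne-1,4-diol. In the forward sense one carbene-catalysed cascade closes ring C by alkyne hydroacylation and then ring C'' by a Stetter addition.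
3. O1–C2 and O1''–C2'' come from a double Mitsunobu etherification of diol 11 with salicylaldehyde 2, with inversion at both carbinols.
4. The two carbinol carbons are set one at a time by BINOL–titanium-controlled alkynylzinc additions using enantiomeric ligands: trimethylsilylacetylene to 4-(methoxymethoxy)benzaldehyde, then the derived alkyne to 4-methoxybenzaldehyde.
5. Acid finally removes the five MOM groups and lets C3 and C3'' settle trans to their neighbouring aryl groups.

Key step: step 9

Remark: flavanone numbering is used, unprimed for the 4-methoxyphenyl unit and double-primed for the 4-hydroxyphenyl unit. The target is (2S,3R,2''R,3''S), so both rings are 2,3-trans with opposite absolute sense. The CIP descriptors of the carbinol carbons change along the route (terminal ethynyl < aryl < substituted alkynyl) with no change in spatial arrangement. The facial sense assumed for the BINOL–Ti(OiPr)4 alkynylations is the one established for aryl aldehydes and would be confirmed on 6 and 10 by Mosher ester analysis.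

**Route**

Step 1
Reactants: 1 2,4,6-trihydroxybenzaldehyde
Product: 2 2-hydroxy-4,6-bis(methoxymethoxy)benzaldehyde
Conditions: MOMCl (2.2 equiv), iPr2NEt, CH2Cl2, 0 °C
Reagents that add atoms: chloromethyl methyl ether, COCCl
Why: Williamson-type O-alkylation (MOM protection) should take the para and one ortho hydroxyl, while the other ortho hydroxyl is held in the hydrogen bond to the formyl group and stays free as the later Mitsunobu nucleophile.

Step 2
Reactants: 3 4-hydroxybenzaldehyde
Product: 4 4-(methoxymethoxy)benzaldehyde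
Conditions: MOMCl, iPr2NEt, CH2Cl2, 0 °C to rt
Reagents that add atoms: chloromethyl methyl ether, COCCl
Why: Williamson-type MOM protection of the only phenol, giving an aldehyde that tolerates organozinc reagents.

Step 3
Reactants: 4 4-(methoxymethoxy)benzaldehyde; 5 trimethylsilylacetylene
Product: 6 (R)-1-[4-(methoxymethoxy)phenyl]-3-(trimethylsilyl)prop-2-yn-1-ol
Conditions: 5 (4 equiv), Et2Zn (4 equiv), Cy2NH (5 mol %), Et2O, rt; (S)-BINOL (40 mol %), Ti(OiPr)4 (1 equiv); then 4, rt; aq NH4Cl
Reagents that add atoms: none
Why: BINOL–titanium-catalysed asymmetric addition of an alkynylzinc to an aryl aldehyde, in which the (S)-ligand is expected to direct alkynyl transfer to the Si face of the formyl group and so set the (R)-carbinol.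

Step 4
Reactants: 6 (R)-1-[4-(methoxymethoxy)phenyl]-3-(trimethylsilyl)prop-2-yn-1-ol
Product: 7 (R)-tert-butyl{[1-[4-(methoxymethoxy)phenyl]-3-(trimethylsilyl)prop-2-yn-1-yl]oxy}dimethylsilane
Conditions: TBSCl, imidazole, DMF, rt
Reagents that add atoms: tert-butyldimethylsilyl chloride, CC(C)(C)[Si](C)(C)Cl
Why: Standard silylation of a secondary alcohol, which leaves the stereocentre untouched and keeps a zinc alkoxide out of the second alkynylation.

Step 5
Reactants: 7 (R)-tert-butyl{[1-[4-(methoxymethoxy)phenyl]-3-(trimethylsilyl)prop-2-yn-1-yl]oxy}dimethylsilane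
Product: 8 (S)-tert-butyl{[1-[4-(methoxymethoxy)phenyl]prop-2-yn-1-yl]oxy}dimethylsilane
Conditions: K2CO3 (20 mol %), MeOH, rt
Reagents that add atoms: none
Why: Base-catalysed methanolysis of the C(sp)–Si bond (protodesilylation) should free the terminal alkyne while the O–silyl and MOM ethers are inert; the descriptor becomes S only because ethynyl ranks below aryl.

Step 6
Reactants: 8 (S)-tert-butyl{[1-[4-(methoxymethoxy)phenyl]prop-2-yn-1-yl]oxy}dimethylsilane; 9 4-methoxybenzaldehyde
Product: 10 (1S,4R)-4-[(tert-butyldimethylsilyl)oxy]-1-(4-methoxyphenyl)-4-[4-(methoxymethoxy)phenyl]but-2-yn-1-ol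
Conditions: 8 (2 equiv), Et2Zn (2 equiv), Cy2NH (5 mol %), Et2O, rt; (R)-BINOL (40 mol %), Ti(OiPr)4 (1 equiv); then 9 (1 equiv), rt; aq NH4Cl; excess 8 recovered
Reagents that add atoms: none
Why: A second BINOL–titanium-catalysed alkynylzinc addition, in which the (R)-ligand is expected to direct attack to the Re face and set the (S)-carbinol under catalyst control, the existing stereocentre lying across the alkyne and too far away to interfere.

Step 7
Reactants: 10 (1S,4R)-4-[(tert-butyldimethylsilyl)oxy]-1-(4-methoxyphenyl)-4-[4-(methoxymethoxy)phenyl]but-2-yn-1-ol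
Product: 11 (1S,4R)-1-(4-methoxyphenyl)-4-[4-(methoxymethoxy)phenyl]but-2-yne-1,4-diol
Conditions: TBAF, AcOH (1 equiv), THF, 0 °C to rt
Reagents that add atoms: none
Why: Fluoride-induced desilylation, buffered with acetic acid so that the base-sensitive diarylbutynediol does not isomerise; since the two carbinols were set independently, a wrong configuration at either centre gives a diastereomer that chromatography or crystallisation of 11 should remove.

Step 8
Reactants: 11 (1S,4R)-1-(4-methoxyphenyl)-4-[4-(methoxymethoxy)phenyl]but-2-yne-1,4-diol; 2 2-hydroxy-4,6-bis(methoxymethoxy)benzaldehyde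
Product: 12 2,2'-{[(1R,4S)-1-(4-methoxyphenyl)-4-[4-(methoxymethoxy)phenyl]but-2-yne-1,4-diyl]bis(oxy)}bis[4,6-bis(methoxymethoxy)benzaldehyde]
Conditions: 2 (2.5 equiv), PPh3, DIAD, toluene, −20 °C to rt
Reagents that add atoms: none
Why: Double Mitsunobu etherification, in which the acidic salicylaldehyde phenol displaces each alkoxyphosphonium by SN2 with inversion and turns the (1S,4R) diol into the (1R,4S) bis-ether, low temperature and a nonpolar solvent holding back ionisation of the alkoxybenzylic centres.

Step 9
Reactants: 12 2,2'-{[(1R,4S)-1-(4-methoxyphenyl)-4-[4-(methoxymethoxy)phenyl]but-2-yne-1,4-diyl]bis(oxy)}bis[4,6-bis(methoxymethoxy)benzaldehyde]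
Product: 14 (2S,3R)-3-[(2R,3S)-5,7-bis(methoxymethoxy)-2-[4-(methoxymethoxy)phenyl]-4-oxochroman-3-yl]-5,7-bis(methoxymethoxy)-2-(4-methoxyphenyl)chroman-4-one, via the (E)-3-ylidenechroman-4-one aldehyde 13 (not isolated)
Conditions: 3-mesityl-5,6,7,8-tetrahydro-4H-cyclohepta[d]thiazol-3-ium perchlorate (20 mol %), K2CO3 (40 mol %), THF, 70 °C
Reagents that add atoms: none
Why: The thiazol-2-ylidene freed by K2CO3 adds to one formyl group, and the Breslow intermediate transfers its acyl carbon to the near alkyne carbon and its hydroxyl proton to the far one in a concerted syn addition, giving enone 13; the carbene then turns the second formyl group into a Breslow intermediate that adds to the enone β-carbon C3'' (Stetter reaction), and the enolate is protonated at C3. The closest known reaction is the carbene-catalysed hydroacylation of unactivated alkynes in O-propargyl salicylaldehydes and its one-pot continuation by a Stetter addition, here run with both aldehydes in the same molecule. Ring C closes 6-exo-dig (C4–C3) and ring C'' closes 6-exo-trig (C4''–C3''), and the same product results whichever formyl group reacts first. C3'' is set in the Stetter step by C2'': allylic 1,3-strain keeps the C2''–H bond in the plane of the enone, so the tethered acyl anion equivalent attacks the face away from the C2'' aryl group and the new ring is 2'',3''-trans. C3 is set by protonation of the enolate, and because C3 and C3'' are each α to a ketone the diequatorial trans,trans isomer is the thermodynamic one. The step needs exo over endo closure, which the three-atom O–C–C tether secures, and intact C2 and C2'', which a substoichiometric, poorly soluble carbonate base and a fast intramolecular second cyclisation secure by leaving 13 no time to isomerise to a flavone or a deconjugated enol ether.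

Step 10
Reactants: 14 (2S,3R)-3-[(2R,3S)-5,7-bis(methoxymethoxy)-2-[4-(methoxymethoxy)phenyl]-4-oxochroman-3-yl]-5,7-bis(methoxymethoxy)-2-(4-methoxyphenyl)chroman-4-one
Product: 15 (2S,3R)-3-[(2R,3S)-5,7-dihydroxy-2-(4-hydroxyphenyl)-4-oxochroman-3-yl]-5,7-dihydroxy-2-(4-methoxyphenyl)chroman-4-one (CNP0196568.3)
Conditions: 3 M aq HCl, MeOH, 50 °C, continued until the C3/C3'' epimer composition no longer changes
Reagents that add atoms: none
Why: Acid-catalysed acetal exchange should remove the five MOM ethers as dimethoxymethane, and the same medium enolises C3 and C3'' so that any cis epimer from step 9 converges on the trans,trans compound, while the aryl methyl ether and the acid-stable C2 and C2'' centres are unaffected.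

**Compound list**

1 | 2,4,6-trihydroxybenzaldehyde | O=Cc1c(O)cc(O)cc1O | starting material
2 | 2-hydroxy-4,6-bis(methoxymethoxy)benzaldehyde | O=Cc1c(O)cc(OCOC)cc1OCOC | intermediate
3 | 4-hydroxybenzaldehyde | O=Cc1ccc(O)cc1 | starting material
4 | 4-(methoxymethoxy)benzaldehyde | O=Cc1ccc(OCOC)cc1 | intermediate
5 | trimethylsilylacetylene | C#C[Si](C)(C)C | starting material
6 | (R)-1-[4-(methoxymethoxy)phenyl]-3-(trimethylsilyl)prop-2-yn-1-ol | C[Si](C)(C)C#C[C@H](O)c1ccc(OCOC)cc1 | intermediate
7 | (R)-tert-butyl{[1-[4-(methoxymethoxy)phenyl]-3-(trimethylsilyl)prop-2-yn-1-yl]oxy}dimethylsilane | C[Si](C)(C)C#C[C@H](O[Si](C)(C)C(C)(C)C)c1ccc(OCOC)cc1 | intermediate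
8 | (S)-tert-butyl{[1-[4-(methoxymethoxy)phenyl]prop-2-yn-1-yl]oxy}dimethylsilane | C#C[C@H](O[Si](C)(C)C(C)(C)C)c1ccc(OCOC)cc1 | intermediate
9 | 4-methoxybenzaldehyde | COc1ccc(C=O)cc1 | starting material
10 | (1S,4R)-4-[(tert-butyldimethylsilyl)oxy]-1-(4-methoxyphenyl)-4-[4-(methoxymethoxy)phenyl]but-2-yn-1-ol | COc1ccc([C@H](O)C#C[C@H](O[Si](C)(C)C(C)(C)C)c2ccc(OCOC)cc2)cc1 | intermediate
11 | (1S,4R)-1-(4-methoxyphenyl)-4-[4-(methoxymethoxy)phenyl]but-2-yne-1,4-diol | COc1ccc([C@H](O)C#C[C@H](O)c2ccc(OCOC)cc2)cc1 | intermediate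
12 | 2,2'-{[(1R,4S)-1-(4-methoxyphenyl)-4-[4-(methoxymethoxy)phenyl]but-2-yne-1,4-diyl]bis(oxy)}bis[4,6-bis(methoxymethoxy)benzaldehyde] | COc1ccc([C@@H](Oc2cc(OCOC)cc(OCOC)c2C=O)C#C[C@@H](Oc2cc(OCOC)cc(OCOC)c2C=O)c2ccc(OCOC)cc2)cc1 | intermediate
13 | 2-{[(1R,2E)-2-[(2R)-5,7-bis(methoxymethoxy)-2-(4-methoxyphenyl)-4-oxochroman-3-ylidene]-1-[4-(methoxymethoxy)phenyl]ethyl]oxy}-4,6-bis(methoxymethoxy)benzaldehyde (drawn for closure of ring C first) | COc1ccc([C@H]2Oc3cc(OCOC)cc(OCOC)c3C(=O)/C2=C/[C@@H](Oc2cc(OCOC)cc(OCOC)c2C=O)c2ccc(OCOC)cc2)cc1 | intermediate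
14 | (2S,3R)-3-[(2R,3S)-5,7-bis(methoxymethoxy)-2-[4-(methoxymethoxy)phenyl]-4-oxochroman-3-yl]-5,7-bis(methoxymethoxy)-2-(4-methoxyphenyl)chroman-4-one | COc1ccc([C@H]2Oc3cc(OCOC)cc(OCOC)c3C(=O)[C@@H]2[C@@H]2C(=O)c3c(OCOC)cc(OCOC)cc3O[C@H]2c2ccc(OCOC)cc2)cc1 | intermediate
15 | (2S,3R)-3-[(2R,3S)-5,7-dihydroxy-2-(4-hydroxyphenyl)-4-oxochroman-3-yl]-5,7-dihydroxy-2-(4-methoxyphenyl)chroman-4-one | COc1ccc([C@H]2Oc3cc(O)cc(O)c3C(=O)[C@@H]2[C@@H]2C(=O)c3c(O)cc(O)cc3O[C@H]2c2ccc(O)cc2)cc1 | target

**Step count**

Total: 10 steps. Longest linear sequence: 9 steps (3 to 15 through steps 2 to 10).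

**Steps most likely to fail**

Step 9. The 2,6-dioxygenated, electron-rich formyl groups may form the Breslow intermediate too slowly. The carbene and carbonate would then deprotonate the propargylic positions of 12 or the γ-position of enone 13, leading to allene formation, loss of configuration at C2 or C2'', or a stall after the first ring. The fallback is a base-free acyl radical cascade that sets out from 12 and returns at 14. Pinnick oxidation of both formyl groups (NaClO2, NaH2PO4, 2-methylbut-2-ene, t-BuOH/H2O) would give the bis(carboxylic acid) F1. Treatment with (PhSe)2 and PBu3 in CH2Cl2 would convert it into the bis(Se-phenyl selenoester) F2. Slow addition of Bu3SnH with AIBN in benzene at 80 °C should then generate the first aroyl radical, which closes 6-exo-dig onto the alkyne, the vinyl radical being reduced to the enone. The second aroyl radical should add 6-exo-trig to the enone β-carbon (Giese addition), and reduction of the α-keto radical gives 14. Any C3/C3'' epimers are converged in step 10.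

Step 8. The alkoxyphosphonium ions sit on alkoxybenzylic, propargylic carbons and may ionise, which would erode configuration and allow attack at the alkyne terminus to give allenyl ethers. The second etherification on the crowded mono-ether may also be sluggish. The fallback makes the two C–O bonds one at a time around the desilylation; it sets out from 10 and returns at 12, bypassing 11. Mitsunobu reaction of 10 alone with 2 (PPh3, DIAD, toluene, −40 °C) would etherify the 4-methoxyphenyl carbinol while the other oxygen is still silylated, giving 2-{[(1R,4R)-4-[(tert-butyldimethylsilyl)oxy]-1-(4-methoxyphenyl)-4-[4-(methoxymethoxy)phenyl]but-2-yn-1-yl]oxy}-4,6-bis(methoxymethoxy)benzaldehyde F3, which can be freed of its diastereomer at this stage. Desilylation with HF·pyridine in THF at 0 °C would give the mono-ether alcohol F4. A second, separately optimised Mitsunobu reaction with 2 would then give 12.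

Step 6. The bulky, functionalised alkynylzinc may transfer slowly to the electron-rich aldehyde, so that ethyl transfer or incomplete catalyst control lowers the purity of the new carbinol. The fallback separates C–C bond formation from stereocontrol; it sets out from 8 and returns at 10. Deprotonation of 8 with n-BuLi in THF at −78 °C and Weinreb ketone synthesis with N-methoxy-N-methyl-4-methoxybenzamide would give (R)-4-[(tert-butyldimethylsilyl)oxy]-1-(4-methoxyphenyl)-4-[4-(methoxymethoxy)phenyl]but-2-yn-1-one F5. Midland reduction with (S)-Alpine-Borane (B-isopinocampheyl-9-borabicyclo[3.3.1]nonane from (−)-α-pinene) should then deliver hydride with the alkyne as the small group and give the (S)-carbinol of 10.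

**Further compounds**

F1 | step 9 | 2,2'-{[(1R,4S)-1-(4-methoxyphenyl)-4-[4-(methoxymethoxy)phenyl]but-2-yne-1,4-diyl]bis(oxy)}bis[4,6-bis(methoxymethoxy)benzoic acid] | COc1ccc([C@@H](Oc2cc(OCOC)cc(OCOC)c2C(=O)O)C#C[C@@H](Oc2cc(OCOC)cc(OCOC)c2C(=O)O)c2ccc(OCOC)cc2)cc1
F2 | step 9 | bis(Se-phenyl) 2,2'-{[(1R,4S)-1-(4-methoxyphenyl)-4-[4-(methoxymethoxy)phenyl]but-2-yne-1,4-diyl]bis(oxy)}bis[4,6-bis(methoxymethoxy)benzenecarboselenoate] | COc1ccc([C@@H](Oc2cc(OCOC)cc(OCOC)c2C(=O)[Se]c2ccccc2)C#C[C@@H](Oc2cc(OCOC)cc(OCOC)c2C(=O)[Se]c2ccccc2)c2ccc(OCOC)cc2)cc1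
F3 | step 8 | 2-{[(1R,4R)-4-[(tert-butyldimethylsilyl)oxy]-1-(4-methoxyphenyl)-4-[4-(methoxymethoxy)phenyl]but-2-yn-1-yl]oxy}-4,6-bis(methoxymethoxy)benzaldehyde | COc1ccc([C@@H](Oc2cc(OCOC)cc(OCOC)c2C=O)C#C[C@H](O[Si](C)(C)C(C)(C)C)c2ccc(OCOC)cc2)cc1
F4 | step 8 | 2-{[(1R,4R)-4-hydroxy-1-(4-methoxyphenyl)-4-[4-(methoxymethoxy)phenyl]but-2-yn-1-yl]oxy}-4,6-bis(methoxymethoxy)benzaldehyde | COc1ccc([C@@H](Oc2cc(OCOC)cc(OCOC)c2C=O)C#C[C@H](O)c2ccc(OCOC)cc2)cc1
F5 | step 6 | (R)-4-[(tert-butyldimethylsilyl)oxy]-1-(4-methoxyphenyl)-4-[4-(methoxymethoxy)phenyl]but-2-yn-1-one | COc1ccc(C(=O)C#C[C@H](O[Si](C)(C)C(C)(C)C)c2ccc(OCOC)cc2)cc1
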